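Everything rests on opening ring B at O1–C2. C2–C3–C4 then becomes an allyl unit whose C4 terminus, the isopropyl-bearing stereocentre, is bonded to C4a, the nucleophilic carbon between the C5 and C8a carbonyls of ring A. This is the feature the key step exploits. A palladium-catalysed asymmetric allylic alkylation joins syncarpic acid to C4, creating the C4–C4a bond and the C4 stereocentre in one operation and leaving a C2=C3 ylidene on the pinane. Its precursor is the tertiary allylic methyl carbonate obtained from (−)-nopinone and an (E)-3-methylbutenyl metal. Acid-catalysed capture of C2 by the enol oxygen, anti to the gem-dimethyl bridge, finally closes ring B.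

Key step: step 4

Atom labels: chromane numbering for rings A and B (O1, spiro C2, C3, C4, C4a, C5–C8, C8a). Pinane carbons carry primes (C1′, C3′–C7′); C6′ bears the gem-dimethyl group and C7′ is the methylene bridge.

Assumption: (+)-β-pinene, the (1R,5R) enantiomer demanded by the bridgeheads of the target, and syncarpic acid are bought as such.

Step 1
Reactants: 1 (+)-β-pinene
Product: 2 (−)-nopinone [(1S,5R)-6,6-dimethylbicyclo[3.1.1]heptan-2-one]
Conditions: O3, CH2Cl2/MeOH, −78 °C; then Me2S, −78 °C → rt
Reagents that add atoms: ozone [O-][O+]=O
Why: Ozonolysis with reductive work-up cleaves only the exocyclic C=CH2 bond and leaves both bridgehead stereocentres untouched, the standard conversion of β-pinene into nopinone.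

Step 2
Reactants: 3 3-methylbut-1-yne
Product: 5 (E)-1-iodo-3-methylbut-1-ene, via alkenylzirconocene chloride 4 (not isolated)
Conditions: Cp2Zr(H)Cl, CH2Cl2, 0 °C → rt; then I2, 0 °C
Reagents that add atoms: iodine II
Why: Schwartz hydrozirconation adds Zr–H syn across the terminal alkyne with zirconium on the unhindered terminal carbon, and iodinolysis of the C–Zr bond proceeds with retention, so only the E iodide should form.

Step 3
Reactants: 5 (E)-1-iodo-3-methylbut-1-ene; 2 (−)-nopinone
Product: 8 (1S,2R,5R)-6,6-dimethyl-2-[(E)-3-methylbut-1-enyl]bicyclo[3.1.1]heptan-2-yl methyl carbonate, via alkenyllithium 6 (not isolated), via lithium alkoxide 7 (not isolated)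
Conditions: 5, t-BuLi (2 equiv per 5), Et2O, −78 °C; then 2, −78 → −20 °C; then ClCO2Me, THF, −78 °C → rt
Reagents that add atoms: methyl chloroformate COC(=O)Cl
Why: Lithium–iodine exchange keeps the E geometry, the alkenyllithium undergoes 1,2-addition to the ketone from the face turned away from the gem-dimethyl bridge (the usual course for nopinone), which sets C2 with its oxygen on the gem-dimethyl side, and the tertiary alkoxide is O-acylated in the same flask by the small, reactive chloroformate.

Step 4
Reactants: 8 tertiary allylic methyl carbonate; 9 syncarpic acid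
Product: 10 5-hydroxy-2,2,6,6-tetramethyl-4-{(1S,2Z)-1-isopropyl-2-[(1S,5R)-6,6-dimethylbicyclo[3.1.1]heptan-2-ylidene]ethyl}cyclohex-4-ene-1,3-dione (C4a-allylated syncarpic acid with C2=C3 ylidene; C4 cis to C1′)
Conditions: Pd2(dba)3·CHCl3 (2.5 mol %), (S)-t-Bu-PHOX (6 mol %), degassed THF, 0 °C → rt
Reagents that add atoms: none
Why: Zerovalent palladium binds the C3=C4 alkene of 8 on the side opposite the C2–O bond, which is the open face turned towards the C7′ methylene bridge, and expels methyl carbonate (CO2 and methoxide, the base for 9) to give a cationic allyl complex over C2–C3–C4 with the isopropyl group syn; the enolate carbon C4a then attacks C4 from the side away from the metal, so the step is a Tsuji–Trost asymmetric allylic alkylation of a cyclic 1,3-dione that forms C4–C4a and closes no ring. Regioselectivity for C4 is secured by the substrate, because C2 is fully substituted and the only trajectory to it that is anti to palladium runs under the gem-dimethyl bridge. Chemoselectivity for carbon over oxygen follows from reversibility, since an O-allylated syncarpate is itself an allylic leaving group and re-ionises until the C-alkylated trione has collected. Because both displacements are anti and palladium stays on the C7′ face, the C4 configuration is tied to the rotamer about C2–C3 that ionises: C4 lying over C1′ leads to the Z ylidene with the C4 centre of the target, C4 lying over C3′ to the E ylidene with the opposite centre. The new stereocentre C4 is therefore controlled by the ligand, which selects the alkene face at ionisation (and the faster-reacting allyl complex if the two exchange through a σ-allyl bound at C2); (S)-t-Bu-PHOX, a ligand class suited to hindered 1,3-dialkyl and 1,1,3-trisubstituted allyl units, is chosen because attack trans to phosphorus on its favoured allyl rotamer is expected to match this face, and its antipode is equally available. The two outcomes are diastereomers that can be separated, and the ylidene geometry of 10 disappears in step 5.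

Step 5
Reactants: 10 C4a-allylated syncarpic acid
Product: 11 (1′S,2S,4R,5′R)-6,6,6′,6′,8,8-hexamethyl-4-(propan-2-yl)-3,4-dihydrospiro[chromene-2,2′-bicyclo[3.1.1]heptane]-5,7(6H,8H)-dione (target)
Conditions: Tf2NH (5 mol %), CH2Cl2, −78 → −40 °C; Et3N quench
Reagents that add atoms: none
Why: This is a Brønsted-acid-catalysed Markovnikov hydroalkoxylation of the kind that turns C-prenylated cyclic 1,3-diones into chromane-type ethers: protonation at C3 puts the charge on tertiary C2, either of the two equivalent enol oxygens of ring A closes ring B (6-endo-trig) from the open C7′ face anti to the gem-dimethyl bridge and so sets spiro C2, C4 is not touched, and low temperature with a catalytic, non-nucleophilic acid should keep capture ahead of skeletal rearrangement.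

Compound list
1 | (+)-β-pinene, (1R,5R)-6,6-dimethyl-2-methylidenebicyclo[3.1.1]heptane | C=C1CC[C@@H]2C[C@H]1C2(C)C | starting material
2 | (−)-nopinone, (1S,5R)-6,6-dimethylbicyclo[3.1.1]heptan-2-one | O=C1CC[C@@H]2C[C@H]1C2(C)C | intermediate
3 | 3-methylbut-1-yne | CC(C)C#C | starting material
4 | chlorobis(cyclopentadienyl)[(E)-3-methylbut-1-enyl]zirconium (cyclopentadienyl rings drawn σ-bonded) | CC(C)/C=C/[Zr](Cl)(C1C=CC=C1)C1C=CC=C1 | intermediate
5 | (E)-1-iodo-3-methylbut-1-ene | CC(C)/C=C/I | intermediate
6 | (E)-3-methylbut-1-enyllithium | CC(C)/C=C/[Li] | intermediate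
7 | lithium (1S,2R,5R)-6,6-dimethyl-2-[(E)-3-methylbut-1-enyl]bicyclo[3.1.1]heptan-2-olate (alkenyl on the C7′ side, oxygen on the gem-dimethyl side) | CC(C)/C=C/[C@@]1(CC[C@@H]2C[C@H]1C2(C)C)O[Li] | intermediate
8 | (1S,2R,5R)-6,6-dimethyl-2-[(E)-3-methylbut-1-enyl]bicyclo[3.1.1]heptan-2-yl methyl carbonate | CC(C)/C=C/[C@@]1(CC[C@@H]2C[C@H]1C2(C)C)OC(=O)OC | intermediate
9 | syncarpic acid, 2,2,4,4-tetramethylcyclohexane-1,3,5-trione | CC1(C)C(=O)CC(=O)C(C)(C)C1=O | starting material
10 | C4a-allylated syncarpic acid, enol form, C4 (S), Z ylidene (C4 cis to C1′), bridgeheads as in 1 | CC(C)[C@H](C1=C(O)C(C)(C)C(=O)C(C)(C)C1=O)/C=C2/CC[C@@H]3C[C@H]2C3(C)C | intermediate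
11 | CNP0534730.2, spiro ether with C2 (S), C4 (R), O1 anti to the gem-dimethyl bridge | CC(C)[C@H]1C[C@]2(CC[C@@H]3C[C@H]2C3(C)C)OC2=C1C(=O)C(C)(C)C(=O)C2(C)C | target

Total steps: 5. Longest linear sequence: 4 (steps 1, 3, 4, 5).

Steps most likely to fail

1. Step 4.
- **What may go wrong:** facial selection at ionisation may follow the intrinsic rotamer preference of the pinane and not the ligand. The weakly nucleophilic, crowded enolate may attack the isopropyl-bearing terminus only slowly. The allyl complex may lose a proton to give dienes.
- **Fallback (sets out from 9 and 1, comes back at 11):** both ring-B bonds are made by cycloaddition instead of by allylation. Knoevenagel condensation of 9 with isobutyraldehyde (catalytic piperidine, CH2Cl2) gives isobutylidene syncarpic acid F1. The exocyclic alkene of 1 takes up this oxadiene in an inverse-demand hetero-Diels–Alder reaction on the face anti to the gem-dimethyl bridge, with oxygen going to C2 and C4 to the CH2 terminus. C4 is not controlled in this way, so 11 has to be separated by chromatography from its C4 epimer F2.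

2. Step 5.
- **What may go wrong:** a Wagner–Meerwein shift or opening of the cyclobutane in the C2 cation may occur before the oxygen arrives. Capture may come from the gem-dimethyl side. The tertiary vinylogous ester may re-ionise on prolonged contact with acid.
- **Fallback (sets out from 10, comes back at 11):** ring B is closed pericyclically, without any charge at C2. DDQ in 1,4-dioxane abstracts hydride from the doubly activated C4–H, as in the oxidative cyclisation of prenylated phenols to chromenes. The resulting oxatriene undergoes oxa-6π electrocyclisation to the 4-isopropyl spiro-2H-pyran F3. Hydrogenation of C3=C4 (H2, Pd/C, EtOAc) from the ring-B face that carries C3′, away from C1′ and its bridges, should place the C4 hydrogen cis to C3′ as in 11. This gives up the C4 centre made in step 4 and sets it again by substrate control.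

3. Step 3.
- **What may go wrong:** the alkenyllithium may enolise 2, the hindered tertiary alkoxide may be acylated incompletely, and the carbonate may ionise during purification.
- **Fallback (sets out from 3 and 2, comes back at 7):** 3 is deprotonated with n-BuLi to lithium 3-methylbut-1-ynide F4, a slimmer and less basic nucleophile. It adds to 2 from the same face to give the propargylic alcohol F5. Hydroxyl-directed trans-hydroalumination with NaAlH2(OCH2CH2OMe)2 in THF, followed by protonolysis, gives the (E)-allylic alcohol F6, which can be purified. n-BuLi then regenerates 7 for acylation under controlled stoichiometry.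

Further compounds
F1 | step 4 | isobutylidene syncarpic acid, 2,2,4,4-tetramethyl-6-(2-methylpropylidene)cyclohexane-1,3,5-trione | CC(C)C=C1C(=O)C(C)(C)C(=O)C(C)(C)C1=O
F2 | step 4 | C4 epimer of 11 (C2 S, C4 S) | CC(C)[C@@H]1C[C@]2(CC[C@@H]3C[C@H]2C3(C)C)OC2=C1C(=O)C(C)(C)C(=O)C2(C)C
F3 | step 5 | 4-isopropyl spiro-2H-pyran, 3,4-didehydro-11 with the spiro centre as in 11 | CC(C)C1=C[C@]2(CC[C@@H]3C[C@H]2C3(C)C)OC2=C1C(=O)C(C)(C)C(=O)C2(C)C
F4 | step 3 | lithium 3-methylbut-1-ynide | CC(C)C#C[Li]
F5 | step 3 | (1S,2S,5R)-6,6-dimethyl-2-(3-methylbut-1-ynyl)bicyclo[3.1.1]heptan-2-ol | CC(C)C#C[C@@]1(CC[C@@H]2C[C@H]1C2(C)C)O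
F6 | step 3 | (1S,2R,5R)-6,6-dimethyl-2-[(E)-3-methylbut-1-enyl]bicyclo[3.1.1]heptan-2-ol | CC(C)/C=C/[C@@]1(CC[C@@H]2C[C@H]1C2(C)C)O
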